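## Retrosynthetic overview

1. The C17 aldehyde comes from the primary alcohol of an 8,17-diol, made by equatorial addition of a hydroxymethyl anion equivalent to an 8-ketone (sets C8). The 8-ketone comes from a C8=C9 alkene by hydroboration–oxidation, and the alkene from a C9 enol triflate plus a zinc reagent carrying the whole (Z)-enoate chain, whose geometry is inherited from 4-methyl-5,6-dihydro-2H-pyran-2-one.
2. The bicyclic 3,9-dioxo core is made in one flask from three components: 2-methylcyclohex-2-enone (all of ring B), the ketene silyl acetal of methyl isobutyrate (C3, C4 and both C4 methyls) and tert-butyl acrylate (C1, C2), by a Michael/Michael/Dieckmann annulation.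
3. Enabling feature: ring A (C10–C1–C2–C3–C4–C5) has its oxygen at C3 next to the quaternary C4, and is fused through C5–C10, which maps onto the Cβ=Cα bond of an α-methyl enone with its carbonyl at C9. C3 and C9 are 1,5-related through C4–C5–C10 (first Michael), C9 and the C2 carboxyl are 1,5-related through C10–C1 (second Michael), and C4 has no hydrogen, so the C3 ester can only be the acyl acceptor (ring closure).
4. Temporary elements: the C2 ester (removed in step 3), the C9 carbonyl (moved to C8 in steps 2 and 7–9), the C3 ketone level (reduced in step 4) and a triethylsilyl ether.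
5. Ring order: ring B is bought; ring A is the only ring made and is closed in step 1.

Key step: step 1

Locants C1–C17 follow labdane numbering: ring A = C1–C5 and C10, ring B = C5–C10, C17 on C8, side chain C11–C16 on C9.

The enantiomer of the oxazaborolidinium catalyst that gives (S)-C5 in 4 is fixed in a first screen, and the route is written for it.

## Route

Step 1
Reactants: 1 2-methylcyclohex-2-en-1-one; 2 1-methoxy-2-methyl-1-(trimethylsilyloxy)prop-1-ene; 3 tert-butyl prop-2-enoate
Product: 7 tert-butyl (4aR,8aR)-4,4,8a-trimethyl-3,8-dioxodecahydronaphthalene-2-carboxylate (C2 epimers/enol), via silyl enol ether 4 (not isolated), via potassium enolate 5 (not isolated), via ester enolate 6 (not isolated)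
Conditions: 1-(2-methylphenyl)-3,3-diphenyltetrahydro-1H,3H-pyrrolo[1,2-c][1,3,2]oxazaborole (20 mol%, in the antipode that leads to (S)-4), HN(SO2CF3)2 (20 mol%), Ph3PO (25 mol%), toluene, −20 °C; volatiles removed; KOtBu, THF, −20 °C; then 3, −78 °C → rt; aq. NH4Cl
Reagents that add atoms: none
Why: The oxazaborolidinium-activated enone 1 takes up the ketene silyl acetal 2 at C5 on the face left open by the catalyst (Mukaiyama–Michael addition, giving the regiodefined C9=C10 silyl enol ether 4), KOtBu unmasks the potassium enolate 5, this adds to acrylate 3 at C10 (enolate Michael addition), and the ester enolate 6 closes ring A by Dieckmann acylation at the C3 ester, i.e. a Michael–Michael–ring-closure annulation of the MIMIRC type. Ring A is closed 6-exo-trig by the C2 carbanion on the C3 carbonyl, the former enone C5–C10 bond becoming the ring fusion. C5 is set by the chiral catalyst; C10 is set by the substrate, the acrylate entering anti to the pseudoaxial C5 tert-alkyl group, which gives the trans fusion with C1 and C4 both equatorial on ring B. Chemoselectivity rests on the quaternary C4: the isobutyrate-derived ester has no α-hydrogen and can only accept, so the only closure that ends in a stabilised β-keto ester enolate is C2 to C3, whereas bridged closures from C8 give non-enolisable 1,3-diketones and revert. Regioselectivity for C10 over C8 is secured by releasing the enolate from the regiodefined silyl enol ether at low temperature.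

Step 2
Reactants: 7 tert-butyl (4aR,8aR)-4,4,8a-trimethyl-3,8-dioxodecahydronaphthalene-2-carboxylate
Product: 8 tert-butyl (4aS,8aR)-4,4,8a-trimethyl-3-oxo-8-(trifluoromethanesulfonyloxy)-1,2,3,4,4a,5,6,8a-octahydronaphthalene-2-carboxylate (C2 epimers/enol)
Conditions: KN(SiMe3)2 (2.2 equiv), THF, −78 °C; N-(5-chloropyridin-2-yl)-1,1,1-trifluoro-N-(trifluoromethanesulfonyl)methanesulfonamide (1.1 equiv), −78 → −40 °C
Reagents that add atoms: N-(5-chloropyridin-2-yl)-1,1,1-trifluoro-N-(trifluoromethanesulfonyl)methanesulfonamide, Clc1ccc(nc1)N(S(=O)(=O)C(F)(F)F)S(=O)(=O)C(F)(F)F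
Why: In the dianion the β-keto ester is parked as its stabilised enolate while the C9 ketone, enolisable only towards C8, gives the more nucleophilic enolate that is O-triflated (regiospecific enol triflate formation); no stereocenter is made.

Step 3
Reactants: 8 tert-butyl (4aS,8aR)-4,4,8a-trimethyl-3-oxo-8-(trifluoromethanesulfonyloxy)-1,2,3,4,4a,5,6,8a-octahydronaphthalene-2-carboxylate
Product: 9 (4aS,8aR)-5,5,8a-trimethyl-6-oxo-3,4,4a,5,6,7,8,8a-octahydronaphthalen-1-yl trifluoromethanesulfonate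
Conditions: CF3CO2H/CH2Cl2 (1:3), rt; then toluene, 80 °C
Reagents that add atoms: none
Why: Acidolysis of the tert-butyl ester and loss of CO2 from the β-keto acid (β-keto acid decarboxylation) removes the temporary C2 activating group, the enol triflate being stable to acid.

Step 4
Reactants: 9 (4aS,8aR)-5,5,8a-trimethyl-6-oxo-3,4,4a,5,6,7,8,8a-octahydronaphthalen-1-yl trifluoromethanesulfonate
Product: 10 (4aR,6R,8aR)-6-hydroxy-5,5,8a-trimethyl-3,4,4a,5,6,7,8,8a-octahydronaphthalen-1-yl trifluoromethanesulfonate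
Conditions: NaBH4, MeOH, 0 °C
Reagents that add atoms: none
Why: Borohydride reduction of the 4,4-dimethyl-3-ketone by axial hydride delivery on the unhindered face bearing H5 should give the equatorial (3R) alcohol, as is general for 4,4-dimethyl-3-oxo trans-decalins; the enol triflate is inert.

Step 5
Reactants: 10 (4aR,6R,8aR)-6-hydroxy-5,5,8a-trimethyl-3,4,4a,5,6,7,8,8a-octahydronaphthalen-1-yl trifluoromethanesulfonate
Product: 11 (4aR,6R,8aR)-5,5,8a-trimethyl-6-(triethylsilyloxy)-3,4,4a,5,6,7,8,8a-octahydronaphthalen-1-yl trifluoromethanesulfonate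
Conditions: Et3SiOSO2CF3, 2,6-lutidine, CH2Cl2, −40 → 0 °C
Reagents that add atoms: triethylsilyl trifluoromethanesulfonate, CC[Si](CC)(CC)OS(=O)(=O)C(F)(F)F
Why: Silylation with the silyl triflate protects the hindered neopentyl-type C3 alcohol as an ether that survives steps 7–10 and falls off in dilute acid.

Step 6
Reactants: 12 4-methyl-5,6-dihydro-2H-pyran-2-one
Product: 13 methyl (2Z)-5-bromo-3-methylpent-2-enoate
Conditions: BBr3, CH2Cl2, 0 °C → rt; then MeOH, 0 °C → rt
Reagents that add atoms: boron tribromide, BrB(Br)Br; methanol, CO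
Why: Lewis-acid-assisted bromide opening of the lactone at the O–CH2 bond followed by methanolysis gives the bromo ester (lactone cleavage with BBr3), the (Z) geometry being inherited from the ring.

Step 7
Reactants: 11 (4aR,6R,8aR)-5,5,8a-trimethyl-6-(triethylsilyloxy)-3,4,4a,5,6,7,8,8a-octahydronaphthalen-1-yl trifluoromethanesulfonate; 13 methyl (2Z)-5-bromo-3-methylpent-2-enoate
Product: 15 methyl (2Z)-3-methyl-5-[(4aS,6R,8aR)-5,5,8a-trimethyl-6-(triethylsilyloxy)-3,4,4a,5,6,7,8,8a-octahydronaphthalen-1-yl]pent-2-enoate, via organozinc bromide 14 (not isolated)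
Conditions: 13, Zn dust, I2 (5 mol%), N,N-dimethylacetamide, 70 °C; then 11, PdCl2(dppf) (5 mol%), THF, 50 °C
Reagents that add atoms: none
Why: Zinc insertion into the primary bromide and palladium-catalysed sp2–sp3 Negishi coupling with the enol triflate attaches the complete side chain at C9 with the (Z)-enoate geometry retained, the zinc reagent tolerating ester and silyl ether.

Step 8
Reactants: 15 methyl (2Z)-3-methyl-5-[(4aS,6R,8aR)-5,5,8a-trimethyl-6-(triethylsilyloxy)-3,4,4a,5,6,7,8,8a-octahydronaphthalen-1-yl]pent-2-enoate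
Product: 17 methyl (2Z)-5-[(1S,2S,4aS,6R,8aR)-2-hydroxy-5,5,8a-trimethyl-6-(triethylsilyloxy)decahydronaphthalen-1-yl]-3-methylpent-2-enoate, via alkylborane 16 (not isolated)
Conditions: BH3·SMe2 (1.3 equiv), THF, 0 °C → rt; then 30% H2O2, aq. NaOAc, 0 °C → rt
Reagents that add atoms: hydrogen peroxide, OO
Why: Hydroboration–oxidation should take the electron-rich trisubstituted C8=C9 alkene in preference to the electron-poor enoate, with boron at C8 and hydrogen at C9 added syn from the face opposite the axial C10 methyl, which sets (9S) with the side chain equatorial.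

Step 9
Reactants: 17 methyl (2Z)-5-[(1S,2S,4aS,6R,8aR)-2-hydroxy-5,5,8a-trimethyl-6-(triethylsilyloxy)decahydronaphthalen-1-yl]-3-methylpent-2-enoate
Product: 18 methyl (2Z)-3-methyl-5-[(1S,4aS,6R,8aR)-5,5,8a-trimethyl-2-oxo-6-(triethylsilyloxy)decahydronaphthalen-1-yl]pent-2-enoate
Conditions: 1,1,1-triacetoxy-1,1-dihydro-1,2-benziodoxol-3(1H)-one, NaHCO3, CH2Cl2, rt
Reagents that add atoms: none
Why: Buffered periodinane oxidation of the secondary C8 alcohol gives the 8-ketone without epimerising C9, whose equatorial side chain is also the thermodynamic arrangement.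

Step 10
Reactants: 18 methyl (2Z)-3-methyl-5-[(1S,4aS,6R,8aR)-5,5,8a-trimethyl-2-oxo-6-(triethylsilyloxy)decahydronaphthalen-1-yl]pent-2-enoate
Product: 20 methyl (2Z)-5-[(1S,2R,4aS,6R,8aR)-2-hydroxy-2-(hydroxymethyl)-5,5,8a-trimethyl-6-(triethylsilyloxy)decahydronaphthalen-1-yl]-3-methylpent-2-enoate, via hydroxy silane 19 (not isolated)
Conditions: ClCH2SiMe2(OiPr), Mg, THF → Grignard reagent; CeCl3, THF, −78 °C; 18, −78 → −20 °C; then 30% H2O2, KF, KHCO3, THF/MeOH, rt
Reagents that add atoms: [dimethyl(propan-2-yloxy)silyl]methylmagnesium chloride, CC(C)O[Si](C)(C)C[Mg]Cl; hydrogen peroxide, OO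
Why: The silylmethyl organocerium reagent should add to the ketone and not the ester, along the equatorial trajectory because the axial one is blocked by the syn-axial C10 methyl, which sets (8R) with axial OH and equatorial C17; Tamao–Fleming oxidation then converts C–Si into C–OH (nucleophilic hydroxymethylation).

Step 11
Reactants: 20 methyl (2Z)-5-[(1S,2R,4aS,6R,8aR)-2-hydroxy-2-(hydroxymethyl)-5,5,8a-trimethyl-6-(triethylsilyloxy)decahydronaphthalen-1-yl]-3-methylpent-2-enoate
Product: 22 (2Z)-5-[(1S,2R,4aS,6R,8aR)-2,6-dihydroxy-2-(hydroxymethyl)-5,5,8a-trimethyldecahydronaphthalen-1-yl]-3-methylpent-2-enoic acid, via lithium carboxylate 21 (not isolated)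
Conditions: LiOH·H2O, THF/MeOH/H2O, 45 °C; then 1 M HCl to pH 2, rt
Reagents that add atoms: lithium hydroxide, [Li+].[OH-]
Why: Saponification of the methyl ester and acid cleavage of the triethylsilyl ether in the work-up free the acid and the C3 hydroxyl before the base- and acid-sensitive α-hydroxy aldehyde exists.

Step 12
Reactants: 22 (2Z)-5-[(1S,2R,4aS,6R,8aR)-2,6-dihydroxy-2-(hydroxymethyl)-5,5,8a-trimethyldecahydronaphthalen-1-yl]-3-methylpent-2-enoic acid
Product: 23 (2Z)-5-[(1S,2R,4aS,6R,8aR)-2-formyl-2,6-dihydroxy-5,5,8a-trimethyldecahydronaphthalen-1-yl]-3-methylpent-2-enoic acid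
Conditions: 2,2,6,6-tetramethylpiperidin-1-oxyl (20 mol%), PhI(OAc)2 (1.2 equiv), CH2Cl2, rt
Reagents that add atoms: none
Why: Oxoammonium-catalysed oxidation should select the primary C17 alcohol over the hindered secondary C3 and the tertiary C8 alcohols and stop at the aldehyde under anhydrous conditions, touching no stereocenter.

## Compound list

1 | 2-methylcyclohex-2-en-1-one | CC1=CCCCC1=O | starting material
2 | 1-methoxy-2-methyl-1-(trimethylsilyloxy)prop-1-ene | COC(O[Si](C)(C)C)=C(C)C | starting material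
3 | tert-butyl prop-2-enoate | C=CC(=O)OC(C)(C)C | starting material
4 | methyl 2-methyl-2-[(1S)-2-methyl-3-(trimethylsilyloxy)cyclohex-2-en-1-yl]propanoate | COC(=O)C(C)(C)[C@H]1CCCC(O[Si](C)(C)C)=C1C | intermediate
5 | potassium (3S)-3-(1-methoxy-2-methyl-1-oxopropan-2-yl)-2-methylcyclohex-1-en-1-olate | COC(=O)C(C)(C)[C@H]1CCCC([O-])=C1C.[K+] | intermediate
6 | potassium ester enolate of tert-butyl 3-[(1R,2S)-2-(1-methoxy-2-methyl-1-oxopropan-2-yl)-1-methyl-6-oxocyclohexyl]propanoate | O=C1[C@](C)(CC=C([O-])OC(C)(C)C)[C@@H](C(C)(C)C(=O)OC)CCC1.[K+] | intermediate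
7 | tert-butyl (4aR,8aR)-4,4,8a-trimethyl-3,8-dioxodecahydronaphthalene-2-carboxylate (C2 epimers/enol) | O=C1[C@]2(C)CC(C(=O)OC(C)(C)C)C(=O)C(C)(C)[C@H]2CCC1 | intermediate
8 | tert-butyl (4aS,8aR)-4,4,8a-trimethyl-3-oxo-8-(trifluoromethanesulfonyloxy)-1,2,3,4,4a,5,6,8a-octahydronaphthalene-2-carboxylate (C2 epimers/enol) | FC(F)(F)S(=O)(=O)OC=1[C@]2(C)CC(C(=O)OC(C)(C)C)C(=O)C(C)(C)[C@H]2CCC=1 | intermediate
9 | (4aS,8aR)-5,5,8a-trimethyl-6-oxo-3,4,4a,5,6,7,8,8a-octahydronaphthalen-1-yl trifluoromethanesulfonate | FC(F)(F)S(=O)(=O)OC=1[C@]2(C)CCC(=O)C(C)(C)[C@H]2CCC=1 | intermediate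
10 | (4aR,6R,8aR)-6-hydroxy-5,5,8a-trimethyl-3,4,4a,5,6,7,8,8a-octahydronaphthalen-1-yl trifluoromethanesulfonate | FC(F)(F)S(=O)(=O)OC=1[C@]2(C)CC[C@@H](O)C(C)(C)[C@H]2CCC=1 | intermediate
11 | (4aR,6R,8aR)-5,5,8a-trimethyl-6-(triethylsilyloxy)-3,4,4a,5,6,7,8,8a-octahydronaphthalen-1-yl trifluoromethanesulfonate | FC(F)(F)S(=O)(=O)OC=1[C@]2(C)CC[C@@H](O[Si](CC)(CC)CC)C(C)(C)[C@H]2CCC=1 | intermediate
12 | 4-methyl-5,6-dihydro-2H-pyran-2-one | CC1=CC(=O)OCC1 | starting material
13 | methyl (2Z)-5-bromo-3-methylpent-2-enoate | C/C(=C/C(=O)OC)CCBr | intermediate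
14 | [(3Z)-5-methoxy-3-methyl-5-oxopent-3-en-1-yl]zinc bromide | C/C(=C/C(=O)OC)CC[Zn]Br | intermediate
15 | methyl (2Z)-3-methyl-5-[(4aS,6R,8aR)-5,5,8a-trimethyl-6-(triethylsilyloxy)-3,4,4a,5,6,7,8,8a-octahydronaphthalen-1-yl]pent-2-enoate | C/C(=C/C(=O)OC)CCC=1[C@]2(C)CC[C@@H](O[Si](CC)(CC)CC)C(C)(C)[C@H]2CCC=1 | intermediate
16 | C8 monoalkylborane of 15 (boron on C8 and hydrogen on C9 both on the face opposite the C10 methyl) | C/C(=C/C(=O)OC)CC[C@H]1[C@]2(C)CC[C@@H](O[Si](CC)(CC)CC)C(C)(C)[C@H]2CC[C@@H]1B | intermediate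
17 | methyl (2Z)-5-[(1S,2S,4aS,6R,8aR)-2-hydroxy-5,5,8a-trimethyl-6-(triethylsilyloxy)decahydronaphthalen-1-yl]-3-methylpent-2-enoate | C/C(=C/C(=O)OC)CC[C@H]1[C@]2(C)CC[C@@H](O[Si](CC)(CC)CC)C(C)(C)[C@H]2CC[C@@H]1O | intermediate
18 | methyl (2Z)-3-methyl-5-[(1S,4aS,6R,8aR)-5,5,8a-trimethyl-2-oxo-6-(triethylsilyloxy)decahydronaphthalen-1-yl]pent-2-enoate | C/C(=C/C(=O)OC)CC[C@H]1[C@]2(C)CC[C@@H](O[Si](CC)(CC)CC)C(C)(C)[C@H]2CCC1=O | intermediate
19 | methyl (2Z)-5-[(1S,2R,4aS,6R,8aR)-2-{[dimethyl(propan-2-yloxy)silyl]methyl}-2-hydroxy-5,5,8a-trimethyl-6-(triethylsilyloxy)decahydronaphthalen-1-yl]-3-methylpent-2-enoate | C/C(=C/C(=O)OC)CC[C@H]1[C@]2(C)CC[C@@H](O[Si](CC)(CC)CC)C(C)(C)[C@H]2CC[C@]1(O)C[Si](C)(C)OC(C)C | intermediate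
20 | methyl (2Z)-5-[(1S,2R,4aS,6R,8aR)-2-hydroxy-2-(hydroxymethyl)-5,5,8a-trimethyl-6-(triethylsilyloxy)decahydronaphthalen-1-yl]-3-methylpent-2-enoate | C/C(=C/C(=O)OC)CC[C@H]1[C@]2(C)CC[C@@H](O[Si](CC)(CC)CC)C(C)(C)[C@H]2CC[C@]1(O)CO | intermediate
21 | lithium (2Z)-5-[(1S,2R,4aS,6R,8aR)-2-hydroxy-2-(hydroxymethyl)-5,5,8a-trimethyl-6-(triethylsilyloxy)decahydronaphthalen-1-yl]-3-methylpent-2-enoate | [Li+].C/C(=C/C(=O)[O-])CC[C@H]1[C@]2(C)CC[C@@H](O[Si](CC)(CC)CC)C(C)(C)[C@H]2CC[C@]1(O)CO | intermediate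
22 | (2Z)-5-[(1S,2R,4aS,6R,8aR)-2,6-dihydroxy-2-(hydroxymethyl)-5,5,8a-trimethyldecahydronaphthalen-1-yl]-3-methylpent-2-enoic acid | C/C(=C/C(=O)O)CC[C@H]1[C@]2(C)CC[C@@H](O)C(C)(C)[C@H]2CC[C@]1(O)CO | intermediate
23 | (2Z)-5-[(1S,2R,4aS,6R,8aR)-2-formyl-2,6-dihydroxy-5,5,8a-trimethyldecahydronaphthalen-1-yl]-3-methylpent-2-enoic acid | C/C(=C/C(=O)O)CC[C@H]1[C@]2(C)CC[C@@H](O)C(C)(C)[C@H]2CC[C@]1(O)C=O | target

## Step count and risks

Total: 12 steps. Longest linear sequence: 11 steps (steps 1–5 and 7–12; step 6 is the side-chain branch).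

Steps most likely to fail:

Step 1. What may go wrong: weak enantioface discrimination by the boron Lewis acid on the α-methyl enone, and proton exchange that erodes the regiodefined C10 enolate before C-alkylation. The fallback takes the chirality from a ketone reduction and a [3,3] chirality transfer instead of a catalytic conjugate addition. It sets out from 1. Oxazaborolidine-catalysed borane reduction ((S)-1-methyl-3,3-diphenyltetrahydro-1H,3H-pyrrolo[1,2-c][1,3,2]oxazaborole, BH3·SMe2) should give, by the usual model, (1R)-2-methylcyclohex-2-en-1-ol F1. Acylation with 2-methylpropanoyl chloride and pyridine gives (1R)-2-methylcyclohex-2-en-1-yl 2-methylpropanoate F2. Ireland–Claisen rearrangement (LiN(iPr)2, Me3SiCl, THF, −78 → 60 °C, then aqueous acid) forms the C4–C5 bond suprafacially and gives 2-methyl-2-[(1S)-2-methylcyclohex-2-en-1-yl]propanoic acid F3. MeI/K2CO3 gives the methyl ester F4, hydroboration–oxidation (BH3·SMe2; H2O2, NaOH) the alcohol F5, and periodinane oxidation the ketone F6. Me3SiCl, Et3N, DMF at 100 °C (thermodynamic enol silane) then gives 4, now isolated, where the fallback comes back to the route; 4 goes on through the KOtBu/3 part of step 1 to 7.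

Step 8. What may go wrong: competitive hydroboration or reduction of the conjugated ester alkene, or slow addition of borane to the hindered ring alkene. The fallback replaces hydroboration by dihydroxylation, oxidation and reductive α-deoxygenation. It sets out from 15. OsO4 (cat.) with N-methylmorpholine N-oxide in acetone/water should take the more electron-rich ring alkene, from the face opposite the C10 methyl, and give the 8,9-diol F7. Periodinane oxidation of its secondary hydroxyl gives the 9-hydroxy-8-ketone F8. SmI2 in THF/MeOH at −78 °C cleaves the C9–O bond, and protonation of the samarium enolate (with equilibration by DBU if needed) gives 18, where the fallback comes back to the route.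

Step 12. What may go wrong: glycol cleavage of the 1,2-diol by the hypervalent iodine oxidant, or over-oxidation, in competition with slow oxidation of the neopentyl-type primary alcohol. The fallback takes C17 from a vinyl group by oxidative cleavage instead of alcohol oxidation. It sets out from 18. H2C=CHMgBr with CeCl3 (THF, −78 °C) adds equatorially to give the tertiary allylic alcohol F9. LiOH, then 1 M HCl, gives the acid with free C3 hydroxyl F10. Ozonolysis (O3, CH2Cl2/MeOH, −78 °C, stopped with Sudan red 7B as indicator; then Me2S) of the monosubstituted vinyl group, which should react before the conjugated acid alkene, gives 23, where the fallback comes back to the route.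

Further compounds

F1 | step 1 | (1R)-2-methylcyclohex-2-en-1-ol | O[C@@H]1CCCC=C1C
F2 | step 1 | (1R)-2-methylcyclohex-2-en-1-yl 2-methylpropanoate | CC(C)C(=O)O[C@@H]1CCCC=C1C
F3 | step 1 | 2-methyl-2-[(1S)-2-methylcyclohex-2-en-1-yl]propanoic acid | OC(=O)C(C)(C)[C@H]1CCCC=C1C
F4 | step 1 | methyl 2-methyl-2-[(1S)-2-methylcyclohex-2-en-1-yl]propanoate | COC(=O)C(C)(C)[C@H]1CCCC=C1C
F5 | step 1 | methyl 2-[(1S,2S,3S)-3-hydroxy-2-methylcyclohexyl]-2-methylpropanoate | COC(=O)C(C)(C)[C@H]1CCC[C@H](O)[C@H]1C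
F6 | step 1 | methyl 2-methyl-2-[(1S)-2-methyl-3-oxocyclohexyl]propanoate (C2 epimers) | COC(=O)C(C)(C)[C@H]1CCCC(=O)C1C
F7 | step 8 | methyl (2Z)-5-[(1R,2S,4aR,6R,8aR)-1,2-dihydroxy-5,5,8a-trimethyl-6-(triethylsilyloxy)decahydronaphthalen-1-yl]-3-methylpent-2-enoate | C/C(=C/C(=O)OC)CC[C@@]1(O)[C@]2(C)CC[C@@H](O[Si](CC)(CC)CC)C(C)(C)[C@H]2CC[C@@H]1O
F8 | step 8 | methyl (2Z)-5-[(1R,4aR,6R,8aR)-1-hydroxy-5,5,8a-trimethyl-2-oxo-6-(triethylsilyloxy)decahydronaphthalen-1-yl]-3-methylpent-2-enoate | C/C(=C/C(=O)OC)CC[C@@]1(O)[C@]2(C)CC[C@@H](O[Si](CC)(CC)CC)C(C)(C)[C@H]2CCC1=O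
F9 | step 12 | methyl (2Z)-5-[(1S,2S,4aS,6R,8aR)-2-ethenyl-2-hydroxy-5,5,8a-trimethyl-6-(triethylsilyloxy)decahydronaphthalen-1-yl]-3-methylpent-2-enoate | C/C(=C/C(=O)OC)CC[C@H]1[C@]2(C)CC[C@@H](O[Si](CC)(CC)CC)C(C)(C)[C@H]2CC[C@]1(O)C=C
F10 | step 12 | (2Z)-5-[(1S,2S,4aS,6R,8aR)-2-ethenyl-2,6-dihydroxy-5,5,8a-trimethyldecahydronaphthalen-1-yl]-3-methylpent-2-enoic acid | C/C(=C/C(=O)O)CC[C@H]1[C@]2(C)CC[C@@H](O)C(C)(C)[C@H]2CC[C@]1(O)C=C
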